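The route rests on installing the two benzo-ring bromines last on the carbon skeleton, while the side-chain carbon is still an amide. The key step forms the C5–Br and C6–Br bonds in one operation. It exploits the carbonyl on C3 of the pyrrole ring: together with the C2 bromine and the N1 methyl it shuts C2/C3 to electrophiles and screens C4 and C7, so bromine is left only the neighbouring C5 and C6 of the benzene ring, and the amide cannot fragment as a gramine would. The precursor is 2-bromo-N,N,1-trimethylindole-3-carboxamide, reached by amidation and amide-directed C2 lithiation–bromination; alane reduction of the tribromo amide then gives the target.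

Key step: step 3

Assumption: the target has no stereocentre, axis or configured double bond, so the "single enantiomer" is simply the one achiral constitution and no step has to set or protect configuration.

Step 1
Reactants: 1 1-methylindole-3-carboxylic acid; 2 dimethylamine
Product: 4 N,N,1-trimethylindole-3-carboxamide, via acid chloride 3 (not isolated)
Conditions: (COCl)2 (1.2 equiv), DMF (cat.), CH2Cl2, 0 °C → rt; evaporate; then Me2NH (2 M in THF, 3 equiv), CH2Cl2, 0 °C → rt
Reagents that add atoms: dimethylamine 2, CNC (oxalyl chloride, O=C(Cl)C(=O)Cl, puts chlorine only into intermediate 3)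
Why: Nucleophilic acyl substitution through the acid chloride (Vilsmeier-type activation, then Schotten–Baumann-type aminolysis) is routine for indole-3-carboxylic acids, N1 is already methylated so no N-acylation can compete, and the excess amine takes up the HCl.

Step 2
Reactants: 4 N,N,1-trimethylindole-3-carboxamide; 5 1,2-dibromo-1,1,2,2-tetrachloroethane
Product: 7 2-bromo-N,N,1-trimethylindole-3-carboxamide, via C2-lithio amide 6 (not isolated)
Conditions: LDA (1.2 equiv), THF, −78 °C, 1 h; then BrCl2CCCl2Br (1.3 equiv), THF, −78 °C → rt
Reagents that add atoms: 1,2-dibromo-1,1,2,2-tetrachloroethane 5, BrC(Cl)(Cl)C(Cl)(Cl)Br (the lithium of intermediate 6 comes from LDA, [Li]N(C(C)C)C(C)C)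
Why: Directed ortho-metalation: the C3 dimethylamide binds lithium and, with the inductive pull of N1, makes C2–H the most acidic site, the non-nucleophilic amide base does not add to the carbonyl, and the C2 carbanion attacks a bromine of 5 (halogen transfer with loss of tetrachloroethylene and LiBr) to give the C2 bromide.

Step 3
Reactants: 7 2-bromo-N,N,1-trimethylindole-3-carboxamide; 8 bromine
Product: 11 2,5,6-tribromo-N,N,1-trimethylindole-3-carboxamide, via 2,5-dibromo amide 9 (not isolated), via 2,6-dibromo amide 10 (not isolated)
Conditions: Br2 (2.1 equiv, added in two portions), AcOH, rt, dark; aq. Na2S2O3/NaHCO3 work-up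
Reagents that add atoms: bromine 8, BrBr
Why: Each bromination is an electrophilic aromatic substitution through an arenium (σ-complex) cation that N1 stabilises, directly across C7a for attack at C5 and through the C3a–C3=C2–N1 path for attack at C6; the closest known reaction type is the bromine/acetic acid 5,6-dibromination of indoles carrying a C3 ester or formyl group. No ring is closed and no stereocentre is formed. The step needs positional selectivity for C5 and C6 over C4, C7 and ipso attack at C3: the pyrrole ring is fully substituted and electron-poor (C2–Br, C3–C=O), C4 is screened by the peri amide and C7 by the N1 methyl, so only the two central benzo positions remain open. The first bromine should enter at C5 or C6 (9 or 10) and the second at the remaining one, ortho to the first, so both monobromides converge on 11, after which three halogens and the acyl group should make the ring too electron-poor for a third substitution at room temperature. Running the bromination on the amide and not on the amine avoids retro-Mannich fragmentation and N-bromination or oxidation of a basic benzylic amine.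

Step 4
Reactants: 11 2,5,6-tribromo-N,N,1-trimethylindole-3-carboxamide
Product: 12 2,5,6-tribromo-1-methylgramine
Conditions: AlH3·NMe2Et (0.5 M in toluene, 2 equiv), THF, 0 °C → rt; aq. Rochelle salt
Reagents that add atoms: none
Why: Amide-to-amine reduction by alane: aluminium binds the carbonyl oxygen, hydride adds, the O-aluminated hemiaminal collapses to an iminium ion that takes a second hydride, and since alane is a neutral electrophilic hydride without the electron-transfer and ate-complex reactivity of LiAlH4, the three C–Br bonds (including the activated C2–Br) should stay intact.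

Compound list
1 | 1-methylindole-3-carboxylic acid | Cn1cc(C(=O)O)c2ccccc21 | starting material
2 | dimethylamine | CNC | starting material
3 | 1-methylindole-3-carbonyl chloride | Cn1cc(C(=O)Cl)c2ccccc21 | intermediate
4 | N,N,1-trimethylindole-3-carboxamide | CN(C)C(=O)c1cn(C)c2ccccc12 | intermediate
5 | 1,2-dibromo-1,1,2,2-tetrachloroethane | BrC(Cl)(Cl)C(Cl)(Cl)Br | starting material
6 | 2-lithio-N,N,1-trimethylindole-3-carboxamide | [Li]c1c(C(=O)N(C)C)c2ccccc2n1C | intermediate
7 | 2-bromo-N,N,1-trimethylindole-3-carboxamide | CN(C)C(=O)c1c(Br)n(C)c2ccccc12 | intermediate
8 | bromine | BrBr | starting material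
9 | 2,5-dibromo-N,N,1-trimethylindole-3-carboxamide | CN(C)C(=O)c1c(Br)n(C)c2ccc(Br)cc12 | intermediate
10 | 2,6-dibromo-N,N,1-trimethylindole-3-carboxamide | CN(C)C(=O)c1c(Br)n(C)c2cc(Br)ccc12 | intermediate
11 | 2,5,6-tribromo-N,N,1-trimethylindole-3-carboxamide | CN(C)C(=O)c1c(Br)n(C)c2cc(Br)c(Br)cc12 | intermediate
12 | 2,5,6-tribromo-1-methylgramine | CN(C)Cc1c(Br)n(C)c2cc(Br)c(Br)cc12 | target

Total step count: 4. Longest linear sequence: 4 steps (1 → 4 → 7 → 11 → 12).

Steps most likely to fail

Step 3.
- Risk: the C2 bromine twists the dimethylamide out of the indole plane, so the carbonyl may lose part of its hold on the ring. Bromine could then be delivered to C4 or C7, add at C3 with later hydrolysis at C2 to oxindole-type material, or enter a third time.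
- Fallback: change the order of the halogenations, setting out from 4 and returning at 11. The amide of 4 is unhindered and conjugated, as in the ester and aldehyde precedents. Br2 (2.1 equiv) in AcOH at rt should pass through 5-bromo-N,N,1-trimethylindole-3-carboxamide F1 and 6-bromo-N,N,1-trimethylindole-3-carboxamide F2 to 5,6-dibromo-N,N,1-trimethylindole-3-carboxamide F3. Amide-directed C2 magnesiation of F3 with TMPMgCl·LiCl in THF at −20 °C, a base that tolerates aryl bromides, should give 5,6-dibromo-2-(chloromagnesio)-N,N,1-trimethylindole-3-carboxamide F4. Its quench with 5 rejoins the route at 11.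

Step 4.
- Risk: C–N hydrogenolysis, in which aluminium-assisted ionisation of the benzylic amine of the product gives a 3-methyleneindoleninium ion that takes up hydride. Hydride could also remove the activated C2 bromine, or the reduction could stall because the amide is a vinylogous urea.
- Fallback: rebuild the C–N bond instead of reducing the C=O in place, setting out from 11 and returning at 12. Cp2Zr(H)Cl (1.5 equiv) in THF at rt should add once to the amide to give the O-zirconated hemiaminal F5, which should persist until hydrolytic work-up and then release 2,5,6-tribromo-1-methylindole-3-carbaldehyde F6. Reductive amination of F6 with 2 and NaBH(OAc)3/AcOH in 1,2-dichloroethane gives 12; it is kept at rt so that the amine does not displace the C2 bromide.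

Step 2.
- Risk: the C2-lithio species attacks the comparatively unhindered dimethylamide carbonyl of a second molecule (self-condensation to a diindolyl ketone), or metalation stays incomplete.
- Fallback: metalate at the carboxylate stage, where the directing group is not electrophilic, and form the amide afterwards, setting out from 1 and returning at 7. LDA (2.2 equiv) in THF at −78 °C should give lithium 2-lithio-1-methylindole-3-carboxylate F7. Quench with 5 and mild cold acidification should give 2-bromo-1-methylindole-3-carboxylic acid F8. Activation with carbonyldiimidazole in THF should give (2-bromo-1-methylindol-3-yl)(imidazol-1-yl)methanone F9; this is chloride-free, so the C2 halogen cannot exchange. Addition of 2 rejoins the route at 7.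

Further compounds
F1 | step 3 | 5-bromo-N,N,1-trimethylindole-3-carboxamide | CN(C)C(=O)c1cn(C)c2ccc(Br)cc12
F2 | step 3 | 6-bromo-N,N,1-trimethylindole-3-carboxamide | CN(C)C(=O)c1cn(C)c2cc(Br)ccc12
F3 | step 3 | 5,6-dibromo-N,N,1-trimethylindole-3-carboxamide | CN(C)C(=O)c1cn(C)c2cc(Br)c(Br)cc12
F4 | step 3 | 5,6-dibromo-2-(chloromagnesio)-N,N,1-trimethylindole-3-carboxamide | CN(C)C(=O)c1c([Mg]Cl)n(C)c2cc(Br)c(Br)cc12
F5 | step 4 | chlorobis(cyclopentadienyl)zirconium O-bound hemiaminal of 11, racemic at the hemiaminal carbon (Cp rings drawn σ-bonded) | CN(C)C(O[Zr](Cl)(C1C=CC=C1)C1C=CC=C1)c1c(Br)n(C)c2cc(Br)c(Br)cc12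
F6 | step 4 | 2,5,6-tribromo-1-methylindole-3-carbaldehyde | Cn1c(Br)c(C=O)c2cc(Br)c(Br)cc21
F7 | step 2 | lithium 2-lithio-1-methylindole-3-carboxylate | [Li]c1c(C(=O)[O-])c2ccccc2n1C.[Li+]
F8 | step 2 | 2-bromo-1-methylindole-3-carboxylic acid | Cn1c(Br)c(C(=O)O)c2ccccc21
F9 | step 2 | (2-bromo-1-methylindol-3-yl)(imidazol-1-yl)methanone | Cn1c(Br)c(C(=O)n2ccnc2)c2ccccc21
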